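## Retrosynthetic overview

1. C7–C11 is cut last: a Cu(II)–bis(oxazoline) Mukaiyama aldol of the ring-B enol silane with methyl pyruvate sets C7 and C11.
2. The ring-A pattern (1-OAc, 2-oxo, Δ3, 4-Me) comes from a 2-methoxy-ene-1,4-dione: hydride at C1, then MeLi at C4 / Ac2O trap / hydrolytic 1,3-transposition.
3. Ring B and the quaternary C10 come from an enantioselective Diels–Alder reaction of 2-methoxy-6-methyl-1,4-benzoquinone with 2-(triisopropylsilyloxy)butadiene; the adduct already carries the C7=C8 enol silane needed in line 1.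
4. The quinone (ring A) is made by oxidative dearomatisation of 2-methoxy-6-methylphenol. Ring order: A (from the arene), then B (cycloaddition).

Locants C1–C15 in the text are the eudesmane locants of the target: C1 (CH–OAc), C2 (C=O), C3=C4 (CH3-15 on C4), C5 (H), C6, C7, C8 (C=O), C9, C10 (CH3-14), C11 (C–OH), C12 (CO2Me), C13 (CH3).

Assumption: the (R)-oxazaborolidinium catalyst is taken to deliver the diene to the C5-Re/C6-Si face of quinone 2 (the face that gives 10S); if the sense is the opposite, the (S)-catalyst is used and nothing else changes.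

## Route

Step 1
Reactants: 1 2-methoxy-6-methylphenol
Product: 2 2-methoxy-6-methyl-1,4-benzoquinone
Conditions: O2 (1 atm), Co(salen) (5 mol %), DMF, rt
Reagents that add atoms: dioxygen O=O
Why: Cobalt–salen catalysed aerobic para-oxidation of a phenol (oxidative dearomatisation to the quinone) works here because both ortho positions are blocked, so oxygen enters only at the free para carbon and the arene becomes the cross-conjugated ring-A quinone, with no stereocentre formed.

Step 2
Reactants: 3 methyl vinyl ketone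
Product: 4 2-(triisopropylsilyloxy)buta-1,3-diene
Conditions: TIPSOTf, Et3N, Et2O, 0 °C to rt
Reagents that add atoms: triisopropylsilyl triflate CC(C)[Si](OS(=O)(=O)C(F)(F)F)(C(C)C)C(C)C
Why: Soft enolisation/O-silylation of the enone gives the 2-silyloxydiene, and TIPS is chosen because it survives the cationic Lewis acid of step 3, alkoxide base, MeLi and brief cold dilute acid.

Step 3
Reactants: 2 2-methoxy-6-methyl-1,4-benzoquinone; 4 2-(triisopropylsilyloxy)buta-1,3-diene
Product: 5 (4aR,8aS)-2-methoxy-8a-methyl-7-[(triisopropylsilyl)oxy]-4a,5,8,8a-tetrahydronaphthalene-1,4-dione (cis-fused; H-5 and CH3-14 syn)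
Conditions: (R)-o-tolyl-oxazaborolidine·HNTf2 (20 mol %), CH2Cl2, –78 °C
Reagents that add atoms: none
Why: In this catalytic enantioselective Diels–Alder reaction (chiral oxazaborolidinium Lewis acid) the cation binds the more basic vinylogous-ester carbonyl C4=O, the methoxy-deactivated C2=C3 bond stays inert, and the nucleophilic CH2 terminus of 4 bonds to the methyl-bearing β-carbon, so the quaternary centre C10 (S) is set by catalyst face control, the fusion is cis by suprafacial addition, and the enol silane emerges as C7=C8–OTIPS.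

Step 4
Reactants: 5 cis-fused ene-dione
Product: 7 (4R,4aS,8aS)-4-hydroxy-3-methoxy-4a-methyl-6-[(triisopropylsilyl)oxy]-4a,5,8,8a-tetrahydronaphthalen-1(4H)-one, via trans-enedione 6 (not isolated)
Conditions: t-BuOK (0.2 equiv), THF/t-BuOH, 0 °C to rt; then MeOH, CeCl3·7H2O, NaBH4, –78 °C
Reagents that add atoms: none
Why: Base epimerisation at C5 (the only enolisable C–H, α to C4=O) gives the thermodynamically preferred trans-fused ene-dione with C10 untouched, and the Luche 1,2-reduction then leaves the vinylogous-ester carbonyl C4=O alone while hydride attacks the C1 ketone axially on the face anti to the angular methyl (as in Wieland–Miescher ketone reductions), giving the equatorial C1–OH cis to CH3-14 (1R).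

Step 5
Reactants: 7 hydroxy vinylogous ester
Product: 10 (1R,4aR,8aS)-4,8a-dimethyl-2-oxo-7-[(triisopropylsilyl)oxy]-1,2,4a,5,8,8a-hexahydronaphthalen-1-yl acetate, via dilithium dialkoxide 8 (not isolated), via diacetate 9 (not isolated)
Conditions: MeLi (3 equiv), THF, –78 °C; Ac2O (6 equiv), –78 to 0 °C; then 0.5 M aq. oxalic acid, THF, 0 °C
Reagents that add atoms: methyllithium [Li]C; acetic anhydride CC(=O)OC(C)=O; water O
Why: This is a Stork–Danheiser alkoxy-enone transposition with in-flask O-acylation, in which MeLi (after deprotonating C1–OH) adds 1,2 to the vinylogous-ester carbonyl C4, Ac2O caps both lithium alkoxides so the C1 acetate never meets MeLi, and dilute acid ionises the tertiary allylic C4–OAc to the methoxy-stabilised allyl cation that water captures at C2 with loss of methanol to give the 3-en-2-one, while C1, C5, C10 and the TIPS enol ether are untouched.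

Step 6
Reactants: 10 acetoxy enone enol silane; 11 methyl pyruvate
Product: 12 methyl (2S)-2-[(2R,4aS,5R,8aR)-5-acetoxy-4a,8-dimethyl-3,6-dioxo-1,2,3,4,4a,5,6,8a-octahydronaphthalen-2-yl]-2-hydroxypropanoate (CNP0211188.1)
Conditions: [Cu((S,S)-t-Bu-box)](OTf)2 (1.1 equiv), 11 (3 equiv), THF, –78 to –40 °C; pH 7 buffer
Reagents that add atoms: none
Why: In this copper(II)–bis(oxazoline) Mukaiyama aldol addition to a chelated pyruvate ester (Evans type) the (S,S)-ligand chelate exposes the si face of the ketone (11S), the enol silane is attacked at C7 along the chair-like axial trajectory on the face anti to the axial C10 methyl (7R, side chain cis to H-5), the complex is used stoichiometrically so no silyl-transfer turnover is needed from TIPS, and the cold neutral work-up avoids retro-aldol or epimerisation at C7.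

## Compound list

1 | 2-methoxy-6-methylphenol | COc1cccc(C)c1O | starting material
2 | 2-methoxy-6-methyl-1,4-benzoquinone | COC1=CC(=O)C=C(C)C1=O | intermediate
3 | methyl vinyl ketone (but-3-en-2-one) | CC(=O)C=C | starting material
4 | 2-(triisopropylsilyloxy)buta-1,3-diene | C=CC(=C)O[Si](C(C)C)(C(C)C)C(C)C | intermediate
5 | (4aR,8aS)-2-methoxy-8a-methyl-7-[(triisopropylsilyl)oxy]-4a,5,8,8a-tetrahydronaphthalene-1,4-dione (cis-fused) | CC(C)[Si](OC1=CC[C@H]2C(=O)C=C(OC)C(=O)[C@@]2(C)C1)(C(C)C)C(C)C | intermediate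
6 | (4aS,8aS)-2-methoxy-8a-methyl-7-[(triisopropylsilyl)oxy]-4a,5,8,8a-tetrahydronaphthalene-1,4-dione (trans-fused) | CC(C)[Si](OC1=CC[C@@H]2C(=O)C=C(OC)C(=O)[C@@]2(C)C1)(C(C)C)C(C)C | intermediate (not isolated)
7 | (4R,4aS,8aS)-4-hydroxy-3-methoxy-4a-methyl-6-[(triisopropylsilyl)oxy]-4a,5,8,8a-tetrahydronaphthalen-1(4H)-one | CC(C)[Si](OC1=CC[C@@H]2C(=O)C=C(OC)[C@H](O)[C@@]2(C)C1)(C(C)C)C(C)C | intermediate
8 | dilithium (1R,4aS,8aS)-2-methoxy-4,8a-dimethyl-7-[(triisopropylsilyl)oxy]-1,4,4a,5,8,8a-hexahydronaphthalene-1,4-diolate (C4 epimers, centre lost later) | CC(C)[Si](OC1=CC[C@@H]2C(C)([O-])C=C(OC)[C@H]([O-])[C@@]2(C)C1)(C(C)C)C(C)C.[Li+].[Li+] | intermediate (not isolated)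
9 | (1R,4aS,8aS)-2-methoxy-4,8a-dimethyl-7-[(triisopropylsilyl)oxy]-1,4,4a,5,8,8a-hexahydronaphthalene-1,4-diyl diacetate (C4 epimers, centre lost later) | CC(C)[Si](OC1=CC[C@@H]2C(C)(OC(C)=O)C=C(OC)[C@H](OC(C)=O)[C@@]2(C)C1)(C(C)C)C(C)C | intermediate (not isolated)
10 | (1R,4aR,8aS)-4,8a-dimethyl-2-oxo-7-[(triisopropylsilyl)oxy]-1,2,4a,5,8,8a-hexahydronaphthalen-1-yl acetate | CC(C)[Si](OC1=CC[C@@H]2C(C)=CC(=O)[C@H](OC(C)=O)[C@@]2(C)C1)(C(C)C)C(C)C | intermediate
11 | methyl pyruvate | CC(=O)C(=O)OC | starting material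
12 | methyl (2S)-2-[(2R,4aS,5R,8aR)-5-acetoxy-4a,8-dimethyl-3,6-dioxo-1,2,3,4,4a,5,6,8a-octahydronaphthalen-2-yl]-2-hydroxypropanoate | COC(=O)[C@@](C)(O)[C@H]1C[C@@H]2C(C)=CC(=O)[C@H](OC(C)=O)[C@@]2(C)CC1=O | target

## Step count and risks

Total steps: 6. Longest linear sequence: 5 (1 → 2 → 5 → 7 → 10 → 12); step 2 is a one-step side branch.

Step 3 is the most exposed. The dienophile carbon that must take the new bond is fully substituted, the orientation relies on the catalyst sitting on the vinylogous-ester carbonyl, and the absolute sense is assumed. Fallback: set out from 2 and 4 and run the cycloaddition racemically with an achiral Lewis acid (Et2AlCl, CH2Cl2, –78 °C; same carbonyl complexation, same orientation) to the racemic cis-adduct F1. Carry it through the step-4 protocol via the racemic trans-ene-dione F2 to the racemic alcohol F3, and resolve F3 by preparative chiral SFC. The route is rejoined at 7.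

Step 5 can fail by enolisation at C5 with MeLi, incomplete acetylation of the hindered C1 alkoxide, or loss of the TIPS enol ether in the acid stage. Fallback: set out from 7 and methylenate the vinylogous-ester carbonyl with the Tebbe reagent (2.5 equiv, THF/pyridine, –40 to 0 °C; non-basic, free OH tolerated) to the 2-methoxy-1,3-diene F4. Hydrolyse it on moist silica gel (protonation at the exocyclic CH2) to the hydroxy enone F5, and acetylate (Ac2O, pyridine, DMAP). The route is rejoined at 10.

Step 6 can fail through low reactivity of the TIPS enol silane, a mismatched catalyst/substrate pairing at C11, or loss of the axial C7 configuration. Fallback: set out from 10 and remove the silyl group with buffered fluoride (TBAF/AcOH, THF, 0 °C) to the acetoxy diketone F6. Then run an enamine-catalysed direct aldol with methyl pyruvate 11 (proline-type amine, antipode chosen for 11S, DMSO, rt); the enamine forms only at the saturated C8 ketone and towards C7, away from the quaternary carbon. The route is rejoined at 12.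

## Further compounds

F1 | step 3 | racemic cis-2-methoxy-8a-methyl-7-[(triisopropylsilyl)oxy]-4a,5,8,8a-tetrahydronaphthalene-1,4-dione (rac-5) | CC(C)[Si](OC1=CC[C@H]2C(=O)C=C(OC)C(=O)[C@@]2(C)C1)(C(C)C)C(C)C.CC(C)[Si](OC1=CC[C@@H]2C(=O)C=C(OC)C(=O)[C@]2(C)C1)(C(C)C)C(C)C
F2 | step 3 | racemic trans-2-methoxy-8a-methyl-7-[(triisopropylsilyl)oxy]-4a,5,8,8a-tetrahydronaphthalene-1,4-dione (rac-6) | CC(C)[Si](OC1=CC[C@@H]2C(=O)C=C(OC)C(=O)[C@@]2(C)C1)(C(C)C)C(C)C.CC(C)[Si](OC1=CC[C@H]2C(=O)C=C(OC)C(=O)[C@]2(C)C1)(C(C)C)C(C)C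
F3 | step 3 | racemic 4-hydroxy-3-methoxy-4a-methyl-6-[(triisopropylsilyl)oxy]-4a,5,8,8a-tetrahydronaphthalen-1(4H)-one (rac-7) | CC(C)[Si](OC1=CC[C@@H]2C(=O)C=C(OC)[C@H](O)[C@@]2(C)C1)(C(C)C)C(C)C.CC(C)[Si](OC1=CC[C@H]2C(=O)C=C(OC)[C@@H](O)[C@]2(C)C1)(C(C)C)C(C)C
F4 | step 5 | (1R,4aR,8aS)-2-methoxy-8a-methyl-4-methylidene-7-[(triisopropylsilyl)oxy]-1,4,4a,5,8,8a-hexahydronaphthalen-1-ol | CC(C)[Si](OC1=CC[C@@H]2C(=C)C=C(OC)[C@H](O)[C@@]2(C)C1)(C(C)C)C(C)C
F5 | step 5 | (1R,4aR,8aS)-1-hydroxy-4,8a-dimethyl-7-[(triisopropylsilyl)oxy]-4a,5,8,8a-tetrahydronaphthalen-2(1H)-one | CC(C)[Si](OC1=CC[C@@H]2C(C)=CC(=O)[C@H](O)[C@@]2(C)C1)(C(C)C)C(C)C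
F6 | step 6 | (1R,4aR,8aS)-4,8a-dimethyl-2,7-dioxo-1,2,4a,5,6,7,8,8a-octahydronaphthalen-1-yl acetate | O=C1CC[C@@H]2C(C)=CC(=O)[C@H](OC(C)=O)[C@@]2(C)C1
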